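## The problem

Elemane numbering is used throughout: the cyclohexane is C5–C10, the lactone is C7–C11(=C13)–C12(=O)–O–C8, C10 carries the methyl C14 and the oxirane C1–C2, and C5 carries the acrolein C4(=C3)–C15HO. Target 38 is thus a cyclohexane with a trans-fused α-methylene-γ-butyrolactone at C7/C8, a quaternary C10, an axial C6 hydroxyl and an axial C9 angelate. Six contiguous ring stereocentres (C5–C10) and the exocyclic C1 have to be set. C8 can be bought and directs C7 by anti addition to a butenolide. The trans lactone then locks a single chair in which the C10 methyl and O6 are axial on one face and O9 is axial on the other, so the C9–C10 ring closure and hydride delivery to C6 can be steered by the ring. C5 lies next to C6 and must arrive with the C6 fragment, and C1 sits on a rotating two-carbon arm with no reliable neighbour to control it. The α-methylene lactone and the enal are Michael acceptors, the angelate isomerises to the tiglate, the oxirane is acid-labile, a C6 ketone makes C5 and C7 epimerisable, and base can move the lactone from O8 to O6; these groups must appear late and in a fixed order. The feature that allows a convergent union is that the carbinol carbon C6 is bonded to C7, the β-carbon of the C12 lactone: a C6 acyl anion adding to a C8-substituted butenolide joins the two halves, and the C11 enolate so formed is one carbon (C13) short of the methylene lactone.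

## Retrosynthesis

**Oxirane last (38 ⇒ 37 ⇒ 36).** The C1–O and C2–O bonds are cut back to the C10 vinyl group of enal 36. In the locked chair the equatorial vinyl group should eclipse the axial methyl; its face toward C9 is flanked only by H9, while the face toward C5 is screened by the equatorial C4 substituent. Direct oxygen transfer to the open face would give the 1S epimer. Oxygen is therefore delivered anti, through bromohydrin 37 (bromonium on the open face, water from the other, ring closure), which should give 1R. The step needs the vinyl group to be the only electron-rich alkene, so enal and methylene lactone must already be present.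

**Acrolein and methylene lactone (36 ⇒ 35 ⇒ 34 ⇒ 33 ⇒ 32).** The C15 aldehyde is traced to the C15 methyl of an isopropenyl group (allylic oxidation via alcohol 35). The C11=C13 bond is traced to the dimethylaminomethyl group of 32 by quaternisation (33) and elimination. The amine must be eliminated before oxidants are used, and the methylene lactone must not exist during hydride reduction; this fixes the order.

**C6 and C9 oxygen functions (32 ⇒ 31 ⇒ 30 ⇒ 28).** The C6 carbinol comes from ketone 31, attacked by hydride anti to the axial C10 methyl, and the ketone from the dithiane of 30. The angelate is installed on 28, where O9 is the only free hydroxyl and C6 is still a thioacetal. Differentiating two hindered axial alcohols later would be much harder.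

**Cyclohexane (28 ⇒ 27).** The C9–C10 bond is cut to a C9 aldehyde and a C2–C1=C10 allyl metal. This closure creates the quaternary centre and the vinyl group together. In the six-centre chair transition state with the aldehyde substituent C8 equatorial, a (Z)-allyl unit (C5 cis to C2) places C5 axial on that array. The result is a cis-fused bicyclic arrangement with the new C9–O bond axial and anti to the C10 methyl, as in 38. An (E)-alkene would pass through the trans-fused array and give the C9 epimer, so the Z geometry is required. The allyl donor is a diethyl phosphate, not a bromide, because an allylic bromide would alkylate the tertiary amine. Phosphates with CrCl2/LiI in DMPU are also the conditions under which γ,γ-disubstituted allylchromium reagents keep their geometry.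

**Adjusting the coupling product (27 ⇒ 26 ⇒ 25 ⇒ 24 ⇒ 23).** Only protecting-group and oxidation-state changes separate aldehyde 27 from the coupling product 23. A triethylsilyl ether on O2 and a tert-butyldimethylsilyl ether on O9 are removable in that order with fluoride. A p-methoxybenzyl ether was rejected because its oxidative removal endangers dithiane and amine.

**Key union (23 ⇒ 19 + 5 + 20).** The C6–C7 and C11–C13 bonds are cut together. Lithiated dithiane 19 adds to C7 of butenolide 5 anti to the C8 substituent, and the enolate is trapped by iminium salt 20. Against an aldol or alkylation at C7, this cut uses the natural polarity of the lactone and brings C13 in as a masked methylene that survives hydride reduction. The precursors are far simpler: an acyclic dithiane with one stereocentre and a five-membered chiral-pool lactone.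

**Fragment 1 (5 ⇒ 2 ⇒ 1).** Butenolide 5 comes from commercial lactone 1 by silylation and selenoxide elimination.

**Z-allylic arm of fragment 2 (19 ⇒ 18 ⇒ 17 ⇒ 16).** The (Z)-trisubstituted allylic alcohol is cut at the C10–C14 bond to ynoate 16; syn-methylcupration places C5 cis to the ester. Carboalumination of a terminal alkyne would be shorter but gives the E isomer.

**C5 stereocentre (16 ⇒ 15 ⇒ 14 ⇒ 13 ⇒ 12 ⇒ 10 ⇒ 9 ⇒ 6 + 7).** The alkyne is traced through dibromoalkene 15 to aldehyde 14 and alcohol 13. C5 is set in 10 by a titanium-enolate reaction of imide 9 with trimethyl orthoformate. This brings C6 in as an acetal (then dithiane 12) while C10 is still a carboxyl carbon. A direct asymmetric α-alkenylation of a but-3-enoate was rejected: an α,α-dialkenyl carbonyl compound has a doubly activated α-hydrogen and would racemise or conjugate. Here the only aldehyde on the route (14) has one activating alkene and is consumed at once.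

## Roads not taken

**Alternative 1:** Retro-Cope cut of C5–C10 to the ten-membered dienolide A1. Heating A1 would break C2–C3, form C5–C10 and give the elematriene diol A2.
- Merits: one step creates the quaternary C10 with its vinyl group and the acrolein-bearing C5, with their relative configuration fixed by a chair transition state. C15, C3, C1 and C2 need no oxidation-state changes.
- Weak points: A1 is a stereodefined, fully oxygenated cyclodeca-1,5-diene with a trans lactone, at least as hard to make as 38. The rearrangement is reversible and may stop at a mixture. A2 still needs O6 and O9 told apart for angeloylation, and the vinyl group epoxidised with the same C1 problem.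
- Comparison: this road is better in core step economy and in C5/C10 control. The chosen plan is longer but needs no medium ring and keeps O6 and O9 distinct by oxidation level.

**Alternative 2:** Cut of C9–C10 and O–C1 by an intramolecular nitrile oxide cycloaddition. Aldoxime A3 would be oxidised with NaOCl to nitrile oxide A4, which adds across the (Z)-C10=C1 alkene to give isoxazoline A5.
- Merits: C10 and the C1 oxygen are set in one stereospecific suprafacial event. This is exactly where the chosen plan is weakest, because it must set C1 by late halohydrin chemistry.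
- Weak points: after N–O cleavage C9 is a ketone next to the quaternary centre and must be reduced to the axial alcohol. The C1,C2-diol derivative must be converted into the oxirane. C4 arrives as a ketal-protected acetyl group needing methylenation and oxidation. C13 needs a separate late enolate step, and three different protecting groups are carried.
- Comparison: this road is better for C1. The chosen plan sets against it a convergent three-component union that supplies C13 at once, and a halohydrin/dioxirane pair that places oxygen on opposite faces.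

**Alternative 3:** Cut of C4–C5 and C1–C10 on a preformed ring. Copper-catalysed asymmetric conjugate addition of alkenyl Grignard reagent A7 to enone A6, with aldol trapping of the enolate by chloroacetaldehyde A8, would give ketone A9.
- Merits: three stereocentres (C5, C10, C1) and two C–C bonds from achiral materials in one catalytic operation. The chlorohydrin is a direct oxirane precursor, and the acrolein is carried as its acetal.
- Weak points: enantioselective addition of an α-branched alkenyl nucleophile to an α-methyl enone is demanding. The aldol of a tetrasubstituted enolate with an enolisable, polymerisation-prone aldehyde must control C10 and C1 together. In A9, C7 and C8 are unfunctionalised methylenes, so the whole lactone half and the C6 and C9 configurations must be built later on a crowded ring.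
- Comparison: this road front-loads C1 and C10 better. The chosen plan takes C7, C8 and the lactone intact from the chiral pool and builds the carbocycle around them.

Key step: step 12

Remark: 38 is treated as the open 6-hydroxy-15-aldehyde as drawn, not as a cyclic hemiacetal between O6 and C15.
Remark: α denotes the ring face of H5, H7 and O8; β the face of the C10 methyl and O6.

## Route

Step 1
Reactants: 1 (5R)-5-(hydroxymethyl)oxolan-2-one
Product: 2 (5R)-5-{[tert-butyl(dimethyl)silyl]oxymethyl}oxolan-2-one
Conditions: t-BuMe2SiCl, imidazole, DMF, rt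
Reagents that add atoms: tert-butyl(chloro)dimethylsilane, CC(C)(C)[Si](C)(C)Cl
Why: Imidazole-mediated silylation of a primary alcohol; the stereocentre is not involved.

Step 2
Reactants: 2 (5R)-5-{[tert-butyl(dimethyl)silyl]oxymethyl}oxolan-2-one
Product: 5 (5R)-5-{[tert-butyl(dimethyl)silyl]oxymethyl}furan-2(5H)-one (fragment 1), via α-phenylselanyl lactone 3 (not isolated), via selenoxide 4 (not isolated)
Conditions: LDA, THF, −78 °C; PhSeBr; then 30% H2O2, pyridine, CH2Cl2, 0 °C → rt
Reagents that add atoms: none
Why: α-Selenenylation of the lactone enolate followed by selenoxide syn-elimination; the elimination is not basic, so C8 (C5 of the furanone) should keep its configuration.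

Step 3
Reactants: 6 3-methylbut-3-enoic acid; 7 (4S)-4-benzyl-1,3-oxazolidin-2-one
Product: 9 (4S)-4-benzyl-3-(3-methylbut-3-enoyl)-1,3-oxazolidin-2-one, via mixed pivalic anhydride 8 (not isolated)
Conditions: t-BuCOCl, Et3N, THF, −20 °C; then 7, LiCl, −20 °C → rt
Reagents that add atoms: none
Why: N-Acylation of the oxazolidinone through a mixed anhydride; the low temperature should keep the β,γ-double bond out of conjugation.

Step 4
Reactants: 9 (4S)-4-benzyl-3-(3-methylbut-3-enoyl)-1,3-oxazolidin-2-one
Product: 10 (4S)-4-benzyl-3-[(2R)-2-(dimethoxymethyl)-3-methylbut-3-enoyl]-1,3-oxazolidin-2-one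
Conditions: TiCl4, i-Pr2NEt, CH2Cl2, 0 °C; then HC(OMe)3, 0 °C
Reagents that add atoms: trimethyl orthoformate, COC(OC)OC
Why: Titanium-enolate alkylation with an orthoester-derived oxocarbenium ion; the chelated (Z)-dienolate should react at its α-carbon on the face opposite the benzyl group, which sets C5 and brings C6 in at the aldehyde oxidation level.

Step 5
Reactants: 10 (4S)-4-benzyl-3-[(2R)-2-(dimethoxymethyl)-3-methylbut-3-enoyl]-1,3-oxazolidin-2-one; 11 propane-1,3-dithiol
Product: 12 (4S)-4-benzyl-3-[(2S)-2-(1,3-dithian-2-yl)-3-methylbut-3-enoyl]-1,3-oxazolidin-2-one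
Conditions: BF3·OEt2, CH2Cl2, −20 → 0 °C
Reagents that add atoms: none
Why: Lewis-acid transthioacetalisation of the dimethyl acetal; the imide α-centre resists enolisation because of allylic strain, so C5 should be unchanged (the descriptor changes only through priorities).

Step 6
Reactants: 12 (4S)-4-benzyl-3-[(2S)-2-(1,3-dithian-2-yl)-3-methylbut-3-enoyl]-1,3-oxazolidin-2-one
Product: 13 (2S)-2-(1,3-dithian-2-yl)-3-methylbut-3-en-1-ol
Conditions: LiBH4, MeOH (1 equiv), THF, 0 °C
Reagents that add atoms: none
Why: Reductive cleavage of the N-acyl oxazolidinone to the primary alcohol; the auxiliary 7 is recovered and C5 is untouched.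

Step 7
Reactants: 13 (2S)-2-(1,3-dithian-2-yl)-3-methylbut-3-en-1-ol
Product: 15 2-[(3R)-1,1-dibromo-4-methylpenta-1,4-dien-3-yl]-1,3-dithiane, via aldehyde 14 (not isolated)
Conditions: SO3·pyridine, DMSO, i-Pr2NEt, CH2Cl2, −20 °C; crude 14 then CBr4, PPh3, CH2Cl2, 0 °C
Reagents that add atoms: carbon tetrabromide, BrC(Br)(Br)Br
Why: Parikh–Doering oxidation followed directly by the first stage of the Corey–Fuchs reaction; the β,γ-unsaturated aldehyde is not stored, and conjugation to a tetrasubstituted enal is disfavoured beside the bulky dithiane.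

Step 8
Reactants: 15 2-[(3R)-1,1-dibromo-4-methylpenta-1,4-dien-3-yl]-1,3-dithiane
Product: 16 methyl (4S)-4-(1,3-dithian-2-yl)-5-methylhex-5-en-2-ynoate
Conditions: n-BuLi (2.1 equiv), THF, −78 °C; then ClCO2Me, −78 °C
Reagents that add atoms: methyl chloroformate, COC(=O)Cl
Why: Second stage of the Corey–Fuchs reaction (bromine–lithium exchange, Fritsch–Buttenberg–Wiechell rearrangement) and C-acylation of the lithium acetylide; exchange should outrun deprotonation at C5.

Step 9
Reactants: 16 methyl (4S)-4-(1,3-dithian-2-yl)-5-methylhex-5-en-2-ynoate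
Product: 17 methyl (2Z,4S)-4-(1,3-dithian-2-yl)-3,5-dimethylhexa-2,5-dienoate
Conditions: Me2CuLi (from CuI and MeLi), THF, −78 °C; MeOH quench at −78 °C
Reagents that add atoms: lithium dimethylcuprate, [Li+].C[Cu-]C
Why: syn-Carbocupration of an ynoate; protonation of the alkenylcopper at −78 °C with retention places the new methyl trans and C5 cis to the ester, which is the 2Z geometry needed for the ring closure.

Step 10
Reactants: 17 methyl (2Z,4S)-4-(1,3-dithian-2-yl)-3,5-dimethylhexa-2,5-dienoate
Product: 18 (2Z,4S)-4-(1,3-dithian-2-yl)-3,5-dimethylhexa-2,5-dien-1-ol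
Conditions: DIBAL-H, CH2Cl2, −78 °C
Reagents that add atoms: none
Why: 1,2-Reduction of an enoate with an aluminium hydride at low temperature; the alkene geometry is retained.

Step 11
Reactants: 18 (2Z,4S)-4-(1,3-dithian-2-yl)-3,5-dimethylhexa-2,5-dien-1-ol
Product: 19 {[(2Z,4S)-4-(1,3-dithian-2-yl)-3,5-dimethylhexa-2,5-dien-1-yl]oxy}(triethyl)silane (fragment 2)
Conditions: Et3SiCl, imidazole, CH2Cl2, 0 °C
Reagents that add atoms: chlorotriethylsilane, CC[Si](Cl)(CC)CC
Why: Silylation of the primary allylic alcohol with a group that can later be removed in the presence of the tert-butyldimethylsilyl ether.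

Step 12
Reactants: 19 {[(2Z,4S)-4-(1,3-dithian-2-yl)-3,5-dimethylhexa-2,5-dien-1-yl]oxy}(triethyl)silane; 5 (5R)-5-{[tert-butyl(dimethyl)silyl]oxymethyl}furan-2(5H)-one; 20 N,N-dimethylmethaniminium iodide
Product: 23 (3S,4R,5R)-5-{[tert-butyl(dimethyl)silyl]oxymethyl}-3-[(dimethylamino)methyl]-4-{2-[(3S,4Z)-2,4-dimethyl-6-(triethylsilyloxy)hexa-1,4-dien-3-yl]-1,3-dithian-2-yl}oxolan-2-one, via lithiated dithiane 21 (not isolated), via lithium lactone enolate 22 (not isolated)
Conditions: 19, t-BuLi, THF/HMPA (10:1), −78 °C, 10 min; 5, −78 °C; then 20, −78 → 0 °C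
Reagents that add atoms: none
Why: t-BuLi in THF/HMPA should remove the C6 proton of 19 to give 21; the neighbouring C5–H is held in the plane of the (Z)-alkene by allylic strain and is kinetically shielded. The HMPA-separated 2-alkyl-2-lithiodithiane then adds 1,4 to butenolide 5 at C7, anti to the C8 silyloxymethyl group, forming C6–C7 and giving enolate 22. Enolate 22 is aminomethylated at C11 by iminium ion 20 on the face opposite the new C7 substituent, forming C11–C13. The closest known reaction type is the tandem conjugate addition of lithiated dithianes to butenolides with electrophilic trapping of the enolate, combined with the aminomethylation of lactone enolates by preformed iminium salts. No ring closes. C7 is controlled by C8 (steric shielding of one face of the butenolide), and C11 is controlled by C7 and is erased in step 21. The step needs 1,4- over 1,2-addition (secured by HMPA and the soft sulfur-stabilised anion) and anti facial selectivity (secured by the C8 substituent). C5 of 19 is a spectator, and reagent control by the butenolide should override any mismatch.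

Step 13
Reactants: 23 (3S,4R,5R)-5-{[tert-butyl(dimethyl)silyl]oxymethyl}-3-[(dimethylamino)methyl]-4-{2-[(3S,4Z)-2,4-dimethyl-6-(triethylsilyloxy)hexa-1,4-dien-3-yl]-1,3-dithian-2-yl}oxolan-2-one
Product: 24 (3S,4R,5R)-5-{[tert-butyl(dimethyl)silyl]oxymethyl}-3-[(dimethylamino)methyl]-4-{2-[(3S,4Z)-6-hydroxy-2,4-dimethylhexa-1,4-dien-3-yl]-1,3-dithian-2-yl}oxolan-2-one
Conditions: HF·pyridine, pyridine, THF, 0 °C
Reagents that add atoms: none
Why: Selective desilylation; a primary allylic triethylsilyl ether is cleaved much faster than a primary tert-butyldimethylsilyl ether under buffered HF·pyridine.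

Step 14
Reactants: 24 (3S,4R,5R)-5-{[tert-butyl(dimethyl)silyl]oxymethyl}-3-[(dimethylamino)methyl]-4-{2-[(3S,4Z)-6-hydroxy-2,4-dimethylhexa-1,4-dien-3-yl]-1,3-dithian-2-yl}oxolan-2-one
Product: 25 (2Z,4S)-4-{2-[(2R,3R,4S)-2-{[tert-butyl(dimethyl)silyl]oxymethyl}-4-[(dimethylamino)methyl]-5-oxooxolan-3-yl]-1,3-dithian-2-yl}-3,5-dimethylhexa-2,5-dien-1-yl diethyl phosphate (the O2 diethyl phosphate of 24)
Conditions: (EtO)2P(O)Cl, pyridine, DMAP (cat.), CH2Cl2, 0 °C
Reagents that add atoms: diethyl chlorophosphate, CCOP(=O)(Cl)OCC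
Why: O-Phosphorylation of the allylic alcohol; unlike an allylic bromide, the phosphate should not quaternise the tertiary amine (Menshutkin reaction) and can be stored.

Step 15
Reactants: 25 the O2 diethyl phosphate of 24
Product: 26 the C9 primary alcohol: (2Z,4S)-4-{2-[(2R,3R,4S)-4-[(dimethylamino)methyl]-2-(hydroxymethyl)-5-oxooxolan-3-yl]-1,3-dithian-2-yl}-3,5-dimethylhexa-2,5-dien-1-yl diethyl phosphate
Conditions: HF·pyridine, THF, rt
Reagents that add atoms: none
Why: Fluoride-mediated cleavage of the remaining silyl ether; phosphate triester, dithiane and lactone are stable to HF·pyridine.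

Step 16
Reactants: 26 the C9 primary alcohol
Product: 27 (2R,3R,4S)-3-{2-[(3S,4Z)-6-[(diethoxyphosphoryl)oxy]-2,4-dimethylhexa-1,4-dien-3-yl]-1,3-dithian-2-yl}-4-[(dimethylamino)methyl]-5-oxooxolane-2-carbaldehyde
Conditions: SO3·pyridine, DMSO, i-Pr2NEt, CH2Cl2, −10 °C; used crude
Reagents that add atoms: none
Why: Parikh–Doering oxidation, which tolerates the dithiane and the amine; the low temperature and hindered base should keep the α-oxygenated C8 centre intact.

Step 17
Reactants: 27 (2R,3R,4S)-3-{2-[(3S,4Z)-6-[(diethoxyphosphoryl)oxy]-2,4-dimethylhexa-1,4-dien-3-yl]-1,3-dithian-2-yl}-4-[(dimethylamino)methyl]-5-oxooxolane-2-carbaldehyde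
Product: 28 (5S,7R,8R,9S,10S,11S)-13-(dimethylamino)-9-hydroxy-6,6-(propane-1,3-diyldisulfanediyl)-11,13-dihydroelema-1,3-dien-12,8-olide
Conditions: CrCl2 (excess), LiI (cat.), DMPU, rt, high dilution
Reagents that add atoms: none
Why: Intramolecular Nozaki–Hiyama-type allylation: divalent chromium converts the allylic phosphate (via the iodide) into an allylchromium species that attacks the aldehyde through its γ-carbon C10, closing the six-membered ring in a chair six-centre transition state. With C8 equatorial and the (Z)-allyl unit placing C5 axial on that array, the C9 oxygen should end axial (α) and anti to the C10 methyl (β), the vinyl group equatorial. The carbocycle chair is fixed by the diequatorial trans lactone and the equatorial isopropenyl group; DMPU suppresses E/Z equilibration of the allylchromium.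

Step 18
Reactants: 28 (5S,7R,8R,9S,10S,11S)-13-(dimethylamino)-9-hydroxy-6,6-(propane-1,3-diyldisulfanediyl)-11,13-dihydroelema-1,3-dien-12,8-olide; 29 angelic acid [(2Z)-2-methylbut-2-enoic acid]
Product: 30 (5S,7R,8R,9S,10S,11S)-9-angeloyloxy-13-(dimethylamino)-6,6-(propane-1,3-diyldisulfanediyl)-11,13-dihydroelema-1,3-dien-12,8-olide
Conditions: 29, 2,4,6-trichlorobenzoyl chloride, Et3N, toluene, rt; then 28, DMAP, toluene, 50 °C
Reagents that add atoms: none
Why: Yamaguchi esterification through the mixed anhydride, the standard way to acylate hindered secondary alcohols with angelic acid without Z→E isomerisation; O9 is the only hydroxyl at this stage.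

Step 19
Reactants: 30 (5S,7R,8R,9S,10S,11S)-9-angeloyloxy-13-(dimethylamino)-6,6-(propane-1,3-diyldisulfanediyl)-11,13-dihydroelema-1,3-dien-12,8-olide
Product: 31 (5S,7R,8R,9S,10S,11S)-9-angeloyloxy-13-(dimethylamino)-6-oxo-11,13-dihydroelema-1,3-dien-12,8-olide
Conditions: CF3CO2H (1.1 equiv), PhI(OCOCF3)2, MeCN/H2O (9:1), 0 °C; pH 7 work-up
Reagents that add atoms: water, O
Why: Oxidative dethioacetalisation with a hypervalent iodine reagent; the amine is parked as its ammonium salt, and the acidic, cold conditions should spare the enolisable C5 and C7 centres.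

Step 20
Reactants: 31 (5S,7R,8R,9S,10S,11S)-9-angeloyloxy-13-(dimethylamino)-6-oxo-11,13-dihydroelema-1,3-dien-12,8-olide
Product: 32 (5S,6S,7S,8R,9S,10S,11S)-9-angeloyloxy-13-(dimethylamino)-6-hydroxy-11,13-dihydroelema-1,3-dien-12,8-olide
Conditions: LiAlH(O-t-Bu)3, THF, −78 → −30 °C
Reagents that add atoms: none
Why: Chemoselective ketone reduction by a bulky alkoxyaluminium hydride that leaves ester and lactone alone; the β face of C6 is blocked by the syn-axial C10 methyl, so hydride should enter from the α face and give the axial 6β-alcohol.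

Step 21
Reactants: 32 (5S,6S,7S,8R,9S,10S,11S)-9-angeloyloxy-13-(dimethylamino)-6-hydroxy-11,13-dihydroelema-1,3-dien-12,8-olide
Product: 34 (5S,6S,7S,8R,9S,10S)-9-angeloyloxy-6-hydroxyelema-1,3,11(13)-trien-12,8-olide, via trimethylammonium iodide 33 (not isolated)
Conditions: MeI, MeCN, rt; then aq. NaHCO3, EtOAc, rt
Reagents that add atoms: none
Why: N-Methylation followed by E1cB (Hofmann-type) elimination of trimethylamine from the β-ammonio lactone, the standard unmasking of an α-methylene lactone; the C11 centre is erased.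

Step 22
Reactants: 34 (5S,6S,7S,8R,9S,10S)-9-angeloyloxy-6-hydroxyelema-1,3,11(13)-trien-12,8-olide
Product: 36 (5R,6S,7S,8R,9S,10S)-9-angeloyloxy-6-hydroxy-15-oxoelema-1,3,11(13)-trien-12,8-olide, via allylic alcohol 35 (not isolated)
Conditions: SeO2 (cat.), t-BuOOH, CH2Cl2, rt; then MnO2, CH2Cl2, rt
Reagents that add atoms: tert-butyl hydroperoxide, CC(C)(C)OO; selenium dioxide, O=[Se]=O
Why: Selenium dioxide allylic oxidation (ene reaction, then [2,3]-shift) of the only electron-rich alkene that has allylic hydrogens, methyl being preferred over the hindered C5 methine; MnO2 then oxidises only the allylic alcohol to the enal.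

Step 23
Reactants: 36 (5R,6S,7S,8R,9S,10S)-9-angeloyloxy-6-hydroxy-15-oxoelema-1,3,11(13)-trien-12,8-olide
Product: 37 (1R,5R,6S,7S,8R,9S,10R)-9-angeloyloxy-2-bromo-1,6-dihydroxy-15-oxoelema-3,11(13)-dien-12,8-olide
Conditions: NBS, THF/H2O (3:1), 0 °C, dark
Reagents that add atoms: N-bromosuccinimide, O=C1CCC(=O)N1Br; water, O
Why: Bromohydrin formation on the only electron-rich alkene. Bromonium should form on the vinyl face toward C9 (flanked by H9 only), and water opens it from the opposite face, which places the C1 oxygen in the 1R sense. The regioisomeric bromohydrin would close to the same oxirane.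

Step 24
Reactants: 37 (1R,5R,6S,7S,8R,9S,10R)-9-angeloyloxy-2-bromo-1,6-dihydroxy-15-oxoelema-3,11(13)-dien-12,8-olide
Product: 38 (1R,5R,6S,7S,8R,9S,10R)-9-angeloyloxy-1,2-epoxy-6-hydroxy-15-oxoelema-3,11(13)-dien-12,8-olide (CNP0130022.2)
Conditions: K2CO3, acetone, 0 °C → rt
Reagents that add atoms: none
Why: Intramolecular Williamson etherification (3-exo-tet) of the bromohydrin; the C1–O bond is not broken, so C1 keeps its configuration, and the non-nucleophilic medium spares the Michael acceptors.

## Compound list

1 | (5R)-5-(hydroxymethyl)oxolan-2-one | O=C1CC[C@H](CO)O1 | starting material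
2 | (5R)-5-{[tert-butyl(dimethyl)silyl]oxymethyl}oxolan-2-one | O=C1CC[C@H](CO[Si](C)(C)C(C)(C)C)O1 | intermediate
3 | (5R)-5-{[tert-butyl(dimethyl)silyl]oxymethyl}-3-(phenylselanyl)oxolan-2-one (C3 epimers) | O=C1C([Se]c2ccccc2)C[C@H](CO[Si](C)(C)C(C)(C)C)O1 | intermediate
4 | selenoxide of 3 | O=C1C([Se](=O)c2ccccc2)C[C@H](CO[Si](C)(C)C(C)(C)C)O1 | intermediate
5 | (5R)-5-{[tert-butyl(dimethyl)silyl]oxymethyl}furan-2(5H)-one (fragment 1) | O=C1C=C[C@H](CO[Si](C)(C)C(C)(C)C)O1 | intermediate
6 | 3-methylbut-3-enoic acid | C=C(C)CC(=O)O | starting material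
7 | (4S)-4-benzyl-1,3-oxazolidin-2-one | O=C1N[C@@H](Cc2ccccc2)CO1 | starting material
8 | 3-methylbut-3-enoic pivalic anhydride | C=C(C)CC(=O)OC(=O)C(C)(C)C | intermediate
9 | (4S)-4-benzyl-3-(3-methylbut-3-enoyl)-1,3-oxazolidin-2-one | C=C(C)CC(=O)N1[C@@H](Cc2ccccc2)COC1=O | intermediate
10 | (4S)-4-benzyl-3-[(2R)-2-(dimethoxymethyl)-3-methylbut-3-enoyl]-1,3-oxazolidin-2-one | O=C([C@@H](C(OC)OC)C(C)=C)N1[C@@H](Cc2ccccc2)COC1=O | intermediate
11 | propane-1,3-dithiol | SCCCS | starting material
12 | (4S)-4-benzyl-3-[(2S)-2-(1,3-dithian-2-yl)-3-methylbut-3-enoyl]-1,3-oxazolidin-2-one | O=C([C@@H](C1SCCCS1)C(C)=C)N1[C@@H](Cc2ccccc2)COC1=O | intermediate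
13 | (2S)-2-(1,3-dithian-2-yl)-3-methylbut-3-en-1-ol | OC[C@@H](C1SCCCS1)C(C)=C | intermediate
14 | (2S)-2-(1,3-dithian-2-yl)-3-methylbut-3-enal | O=C[C@@H](C1SCCCS1)C(C)=C | intermediate
15 | 2-[(3R)-1,1-dibromo-4-methylpenta-1,4-dien-3-yl]-1,3-dithiane | BrC(Br)=C[C@@H](C1SCCCS1)C(C)=C | intermediate
16 | methyl (4S)-4-(1,3-dithian-2-yl)-5-methylhex-5-en-2-ynoate | COC(=O)C#C[C@@H](C1SCCCS1)C(C)=C | intermediate
17 | methyl (2Z,4S)-4-(1,3-dithian-2-yl)-3,5-dimethylhexa-2,5-dienoate | S1CCCSC1[C@@H](C(C)=C)/C(C)=C\C(=O)OC | intermediate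
18 | (2Z,4S)-4-(1,3-dithian-2-yl)-3,5-dimethylhexa-2,5-dien-1-ol | S1CCCSC1[C@@H](C(C)=C)/C(C)=C\CO | intermediate
19 | {[(2Z,4S)-4-(1,3-dithian-2-yl)-3,5-dimethylhexa-2,5-dien-1-yl]oxy}(triethyl)silane (fragment 2) | S1CCCSC1[C@@H](C(C)=C)/C(C)=C\CO[Si](CC)(CC)CC | intermediate
20 | N,N-dimethylmethaniminium iodide | C=[N+](C)C.[I-] | starting material
21 | 2-lithio derivative of 19 | [Li]C1(SCCCS1)[C@@H](C(C)=C)/C(C)=C\CO[Si](CC)(CC)CC | intermediate
22 | lithium enolate of the conjugate adduct | [Li+].[O-]C(O[C@@H](CO[Si](C)(C)C(C)(C)C)[C@@H]1C2(SCCCS2)[C@@H](C(C)=C)/C(C)=C\CO[Si](CC)(CC)CC)=C1 | intermediate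
23 | (3S,4R,5R)-5-{[tert-butyl(dimethyl)silyl]oxymethyl}-3-[(dimethylamino)methyl]-4-{2-[(3S,4Z)-2,4-dimethyl-6-(triethylsilyloxy)hexa-1,4-dien-3-yl]-1,3-dithian-2-yl}oxolan-2-one | CN(C)C[C@H]1C(=O)O[C@@H](CO[Si](C)(C)C(C)(C)C)[C@@H]1C2(SCCCS2)[C@@H](C(C)=C)/C(C)=C\CO[Si](CC)(CC)CC | intermediate
24 | (3S,4R,5R)-5-{[tert-butyl(dimethyl)silyl]oxymethyl}-3-[(dimethylamino)methyl]-4-{2-[(3S,4Z)-6-hydroxy-2,4-dimethylhexa-1,4-dien-3-yl]-1,3-dithian-2-yl}oxolan-2-one | CN(C)C[C@H]1C(=O)O[C@@H](CO[Si](C)(C)C(C)(C)C)[C@@H]1C2(SCCCS2)[C@@H](C(C)=C)/C(C)=C\CO | intermediate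
25 | O2 diethyl phosphate of 24 | CN(C)C[C@H]1C(=O)O[C@@H](CO[Si](C)(C)C(C)(C)C)[C@@H]1C2(SCCCS2)[C@@H](C(C)=C)/C(C)=C\COP(=O)(OCC)OCC | intermediate
26 | C9 primary alcohol (25 without the silyl group) | CN(C)C[C@H]1C(=O)O[C@@H](CO)[C@@H]1C2(SCCCS2)[C@@H](C(C)=C)/C(C)=C\COP(=O)(OCC)OCC | intermediate
27 | (2R,3R,4S)-3-{2-[(3S,4Z)-6-[(diethoxyphosphoryl)oxy]-2,4-dimethylhexa-1,4-dien-3-yl]-1,3-dithian-2-yl}-4-[(dimethylamino)methyl]-5-oxooxolane-2-carbaldehyde | CN(C)C[C@H]1C(=O)O[C@@H](C=O)[C@@H]1C2(SCCCS2)[C@@H](C(C)=C)/C(C)=C\COP(=O)(OCC)OCC | intermediate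
28 | (5S,7R,8R,9S,10S,11S)-13-(dimethylamino)-9-hydroxy-6,6-(propane-1,3-diyldisulfanediyl)-11,13-dihydroelema-1,3-dien-12,8-olide | CN(C)C[C@H]1C(=O)O[C@@H]2[C@@H]1C3(SCCCS3)[C@@H](C(C)=C)[C@](C)(C=C)[C@@H]2O | intermediate
29 | angelic acid [(2Z)-2-methylbut-2-enoic acid] | C/C=C(/C)C(=O)O | starting material
30 | (5S,7R,8R,9S,10S,11S)-9-angeloyloxy-13-(dimethylamino)-6,6-(propane-1,3-diyldisulfanediyl)-11,13-dihydroelema-1,3-dien-12,8-olide | CN(C)C[C@H]1C(=O)O[C@@H]2[C@@H]1C3(SCCCS3)[C@@H](C(C)=C)[C@](C)(C=C)[C@@H]2OC(=O)/C(C)=C\C | intermediate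
31 | (5S,7R,8R,9S,10S,11S)-9-angeloyloxy-13-(dimethylamino)-6-oxo-11,13-dihydroelema-1,3-dien-12,8-olide | CN(C)C[C@H]1C(=O)O[C@@H]2[C@@H]1C(=O)[C@@H](C(C)=C)[C@](C)(C=C)[C@@H]2OC(=O)/C(C)=C\C | intermediate
32 | (5S,6S,7S,8R,9S,10S,11S)-9-angeloyloxy-13-(dimethylamino)-6-hydroxy-11,13-dihydroelema-1,3-dien-12,8-olide | CN(C)C[C@H]1C(=O)O[C@@H]2[C@@H]1[C@@H](O)[C@@H](C(C)=C)[C@](C)(C=C)[C@@H]2OC(=O)/C(C)=C\C | intermediate
33 | N-methyl ammonium iodide of 32 | C[N+](C)(C)C[C@H]1C(=O)O[C@@H]2[C@@H]1[C@@H](O)[C@@H](C(C)=C)[C@](C)(C=C)[C@@H]2OC(=O)/C(C)=C\C.[I-] | intermediate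
34 | (5S,6S,7S,8R,9S,10S)-9-angeloyloxy-6-hydroxyelema-1,3,11(13)-trien-12,8-olide | C=C1C(=O)O[C@@H]2[C@@H]1[C@@H](O)[C@@H](C(C)=C)[C@](C)(C=C)[C@@H]2OC(=O)/C(C)=C\C | intermediate
35 | (5S,6S,7S,8R,9S,10S)-9-angeloyloxy-6,15-dihydroxyelema-1,3,11(13)-trien-12,8-olide | C=C1C(=O)O[C@@H]2[C@@H]1[C@@H](O)[C@@H](C(=C)CO)[C@](C)(C=C)[C@@H]2OC(=O)/C(C)=C\C | intermediate
36 | (5R,6S,7S,8R,9S,10S)-9-angeloyloxy-6-hydroxy-15-oxoelema-1,3,11(13)-trien-12,8-olide | C=C1C(=O)O[C@@H]2[C@@H]1[C@@H](O)[C@@H](C(=C)C=O)[C@](C)(C=C)[C@@H]2OC(=O)/C(C)=C\C | intermediate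
37 | (1R,5R,6S,7S,8R,9S,10R)-9-angeloyloxy-2-bromo-1,6-dihydroxy-15-oxoelema-3,11(13)-dien-12,8-olide | C=C1C(=O)O[C@@H]2[C@@H]1[C@@H](O)[C@@H](C(=C)C=O)[C@](C)([C@@H](O)CBr)[C@@H]2OC(=O)/C(C)=C\C | intermediate
38 | (1R,5R,6S,7S,8R,9S,10R)-9-angeloyloxy-1,2-epoxy-6-hydroxy-15-oxoelema-3,11(13)-dien-12,8-olide | C=C1C(=O)O[C@@H]2[C@@H]1[C@@H](O)[C@@H](C(=C)C=O)[C@](C)([C@@H]1CO1)[C@@H]2OC(=O)/C(C)=C\C | target

## Step count and least certain steps

Total step count: 24. Longest linear sequence: 22 steps (steps 3–24, from acid 6); the butenolide branch (steps 1–2) joins at step 12.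

**Step 12 (key step).** The most likely failure is deprotonation at the doubly allylic C5–H instead of C6, which would scramble C5 and give pentadienyl-type products. Further risks are 1,2-addition to the lactone carbonyl and slow addition of the hindered tertiary carbanion. Fallback: the route leaves at 19 and returns at 23. Oxidation of 19 with NaIO4 in aqueous methanol should give the dithiane 1-oxide F1 (sulfoxide epimers). Its C6 proton, between sulfur and sulfinyl, is far more acidic than C5–H and is removed by LDA at −78 °C. Conjugate addition of this sulfinyl-stabilised anion to 5 and trapping with 20 should give the sulfoxide adduct F2. Deoxygenation with (CF3CO)2O/NaI in acetone at −40 °C returns to 23.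

**Step 17 (ring closure).** Partial E/Z equilibration of the allylchromium species would erode the C9 configuration; attack through C2 (eight-membered ring) and simple reduction of the phosphate are the other losses. Fallback: the route leaves at 25 and returns at 28. Stannylation of 25 with Bu3SnAlEt2 and Pd(PPh3)4 should give the allylstannane F3. Buffered TBAF/AcOH then gives the stannyl alcohol F4, and Parikh–Doering oxidation the stannyl aldehyde F5. BF3·OEt2 at −78 °C (one equivalent is held by the amine) closes the ring through an open synclinal transition state. That mode places hydroxyl and vinyl cis whatever the alkene geometry, and gives 28.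

**Steps 23 and 24 (oxirane).** Poor facial discrimination at the rotating vinyl group is the main risk. Participation of the C9 ester carbonyl in opening the bromonium ion would divert material or deliver the C1 epimer. Fallback: the route leaves at 36 and returns at 38. Direct oxygen transfer with dimethyldioxirane in acetone at 0 °C epoxidises only the electron-rich vinyl group. For a given facial preference of the electrophile, direct transfer and the halohydrin sequence place oxygen on opposite faces, so whichever face is intrinsically exposed, one of the two should give the 1R oxirane. No new compound is formed on this path.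

**Step 18 (angelate).** Slow acylation of the axial, neopentyl-type O9 would allow Z→E isomerisation to the tiglate, and prolonged warming could eliminate dimethylamine prematurely. Fallback: the route leaves at 28 and returns at 30. Esterification of 28 with 2-[bis(2,2,2-trifluoroethoxy)phosphoryl]propanoic acid (DCC, DMAP) should give the phosphonate ester F6. Deprotonation with KHMDS/18-crown-6 at −78 °C and addition of acetaldehyde (Z-selective Horner–Wadsworth–Emmons olefination, Still–Gennari variant) builds the angelate double bond on the ester already in place.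

**Steps 19 and 20 (C6 ketone).** Sluggish hydrolysis of the hindered spiro-dithiane and enolisation of the ketone toward C7 (giving the cis-fused lactone) or toward C5 (conjugation of the isopropenyl group) are the risks; incomplete facial selectivity of the hydride is a lesser one. Fallback: the route leaves at 30 and returns at 31. Oxidation of 30 as its trifluoroacetate salt with NaIO4 should give the dithiane 1-oxide F7. This hydrolyses under much milder acid (dilute HCl in THF at 0 °C) than the parent dithiane, and the ketone 31 is reduced at once as in step 20.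

## Further compounds

F1 | step 12 | 1-oxide of dithiane 19 (sulfoxide epimers) | O=S1CCCSC1[C@@H](C(C)=C)/C(C)=C\CO[Si](CC)(CC)CC
F2 | step 12 | dithiane 1-oxide of 23 (sulfoxide epimers) | CN(C)C[C@H]1C(=O)O[C@@H](CO[Si](C)(C)C(C)(C)C)[C@@H]1C2(S(=O)CCCS2)[C@@H](C(C)=C)/C(C)=C\CO[Si](CC)(CC)CC
F3 | step 17 | allylstannane from 25 (tributylstannyl in place of the phosphate) | CN(C)C[C@H]1C(=O)O[C@@H](CO[Si](C)(C)C(C)(C)C)[C@@H]1C2(SCCCS2)[C@@H](C(C)=C)/C(C)=C\C[Sn](CCCC)(CCCC)CCCC
F4 | step 17 | stannyl C9 alcohol | CN(C)C[C@H]1C(=O)O[C@@H](CO)[C@@H]1C2(SCCCS2)[C@@H](C(C)=C)/C(C)=C\C[Sn](CCCC)(CCCC)CCCC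
F5 | step 17 | stannyl C9 aldehyde | CN(C)C[C@H]1C(=O)O[C@@H](C=O)[C@@H]1C2(SCCCS2)[C@@H](C(C)=C)/C(C)=C\C[Sn](CCCC)(CCCC)CCCC
F0 | step 23 | none | none
F6 | step 18 | 9-O-{2-[bis(2,2,2-trifluoroethoxy)phosphoryl]propanoyl} ester of 28 (epimers at the phosphonate carbon) | CN(C)C[C@H]1C(=O)O[C@@H]2[C@@H]1C3(SCCCS3)[C@@H](C(C)=C)[C@](C)(C=C)[C@@H]2OC(=O)C(C)P(=O)(OCC(F)(F)F)OCC(F)(F)F
F7 | step 19 | dithiane 1-oxide of 30 (sulfoxide epimers) | CN(C)C[C@H]1C(=O)O[C@@H]2[C@@H]1C3(S(=O)CCCS3)[C@@H](C(C)=C)[C@](C)(C=C)[C@@H]2OC(=O)/C(C)=C\C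
A1 | alternative 1 | (1(10)E,4Z,6S,7S,8R,9S)-6,9-dihydroxy-15-oxogermacra-1(10),4,11(13)-trien-12,8-olide (both ring alkenes trans within the ring) | C=C1C(=O)O[C@@H]2[C@@H]1[C@@H](O)/C=C(C=O)/CC/C=C(C)/[C@@H]2O
A2 | alternative 1 | 6,9-dihydroxy-15-oxoelema-1,3,11(13)-trien-12,8-olide | C=C1C(=O)O[C@@H]2[C@@H]1[C@@H](O)[C@@H](C(=C)C=O)[C@](C)(C=C)[C@@H]2O
A3 | alternative 2 | C9 aldoxime of the open-chain lactone with 6-O-methoxymethyl, C4 dioxolane and (Z)-C10=C1 allylic silyl ether | C1C(=O)O[C@@H](/C=N/O)[C@@H]1[C@@H](OCOC)[C@@H](C2(C)OCCO2)/C(C)=C\CO[Si](C)(C)C(C)(C)C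
A4 | alternative 2 | nitrile oxide derived from A3 | C1C(=O)O[C@@H](C#[N+][O-])[C@@H]1[C@@H](OCOC)[C@@H](C2(C)OCCO2)/C(C)=C\CO[Si](C)(C)C(C)(C)C
A5 | alternative 2 | lactone-fused cyclohexane isoxazoline | C1C(=O)O[C@@H]2[C@@H]1[C@@H](OCOC)[C@@H](C3(C)OCCO3)[C@]4(C)[C@H](CO[Si](C)(C)C(C)(C)C)ON=C24
A6 | alternative 3 | 4,4-dimethoxy-2-methylcyclohex-2-en-1-one | O=C1C(C)=CC(OC)(OC)CC1
A7 | alternative 3 | (3,3-diethoxyprop-1-en-2-yl)magnesium bromide | CCOC(OCC)C(=C)[Mg]Br
A8 | alternative 3 | chloroacetaldehyde | ClCC=O
A9 | alternative 3 | 2-(2-chloro-1-hydroxyethyl)-3-(3,3-diethoxyprop-1-en-2-yl)-4,4-dimethoxy-2-methylcyclohexanone | O=C1CCC(OC)(OC)[C@@H](C(=C)C(OCC)OCC)[C@]1(C)[C@@H](O)CCl
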